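**Retrosynthetic overview**

1. Chrysomutanin is an (R)-8-hydroxy-3-methylisochroman-1-one whose C5 and O6 are bridged by a (2Z,6Z)-3,7-dimethyldeca-2,6-dienyl chain ending in C10′H(OH)–C(CH3)2–O6, a 14-membered ring fused to the arene.
2. Key disconnection: the C10′–C(CH3)2 bond of that ring. The ether carbon carries O6, two methyls and the carbinol carbon, so it is the α-carbon of an α-aryloxyisobutyric acid; decarboxylation (redox-active ester, CrCl2) turns this natively electrophilic carbon into a tertiary radical and then an alkylchromium nucleophile that adds to a C10′ aldehyde and closes the macrocycle (polarity-reversed union of two oxygenated carbons).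
3. The seco acid–aldehyde comes from O6-alkylation of a 5-alkyl-6,8-dihydroxyisochromanone with an α-bromoisobutyrate; the aryl–C1′ bond comes from a C5 aryl Grignard reagent and a (Z,Z)-allylic bromide built by two syn-carbocuprations of propyne.
4. The iodinated lactone core comes from (R)-propylene oxide, a 3,5-bis(silyloxy)phenyl Grignard reagent, a symmetric double iodination and a carbonylative lactonisation.
5. Ring order: arene (purchased) → six-membered lactone (step 9) → 14-membered ring (step 15); the carbinol configuration is then set by oxidation and CBS reduction (steps 16 and 17).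

Key step: step 15

Assumption: the C8 phenol, hydrogen-bonded to the lactone carbonyl, is carried unprotected from step 11 on; locants C1′–C10′ count the side chain from the arene outwards.

**Route**

Step 1
Reactants: 1 2-(2-bromoethyl)-1,3-dioxolane
Product: 5 (Z)-6-(1,3-dioxolan-2-yl)-4-methylhex-3-en-1-ol, via Grignard reagent 2 (not isolated), via alkylcopper 3 (not isolated), via alkenylcopper 4 (not isolated)
Conditions: Mg, THF, 30 °C; CuBr·SMe2, Et2O/Me2S, −45 °C; propyne, −25 °C; 1-lithio-1-pentyne (1-pentyne + n-BuLi), HMPA, oxirane, −78 → 20 °C; aq. NH4Cl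
Reagents that add atoms: propyne (CC#C); oxirane (C1CO1)
Why: Syn-carbocupration of propyne places the alkyl group and copper cis on the new alkene, and the alkenylcopper, activated as its mixed pentynyl cuprate, opens oxirane with retention, which fixes the Z geometry of the trisubstituted alkene.

Step 2
Reactants: 5 (Z)-6-(1,3-dioxolan-2-yl)-4-methylhex-3-en-1-ol
Product: 6 2-[(Z)-6-iodo-3-methylhex-3-en-1-yl]-1,3-dioxolane
Conditions: I2, PPh3, imidazole, CH2Cl2, 0 °C
Reagents that add atoms: iodine ([I][I])
Why: Appel-type iodination converts the primary alcohol by SN2 displacement of the alkoxyphosphonium ion and leaves the acetal and the alkene untouched.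

Step 3
Reactants: 6 2-[(Z)-6-iodo-3-methylhex-3-en-1-yl]-1,3-dioxolane
Product: 10 2-[(3Z,7Z)-8-iodo-3,7-dimethylocta-3,7-dien-1-yl]-1,3-dioxolane, via Grignard reagent 7 (not isolated), via alkylcopper 8 (not isolated), via alkenylcopper 9 (not isolated)
Conditions: Mg, Et2O, 20 °C; CuBr·SMe2, Et2O/Me2S, −45 °C; propyne, −25 °C; I2, −50 → 0 °C
Reagents that add atoms: propyne (CC#C); iodine ([I][I])
Why: A second syn-carbocupration of propyne by the homoallylic alkylcopper, followed by iodinolysis of the alkenyl–copper bond with retention, should set the second Z-trisubstituted alkene as a geometrically defined alkenyl iodide.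

Step 4
Reactants: 10 2-[(3Z,7Z)-8-iodo-3,7-dimethylocta-3,7-dien-1-yl]-1,3-dioxolane
Product: 12 (2Z,6Z)-9-(1,3-dioxolan-2-yl)-3,7-dimethylnona-2,6-dien-1-ol, via alkenyllithium 11 (not isolated)
Conditions: t-BuLi (2.1 equiv), Et2O, −78 °C; (CH2O)n, −78 → 20 °C; aq. NH4Cl
Reagents that add atoms: formaldehyde as paraformaldehyde (C=O)
Why: Iodine–lithium exchange proceeds with retention of alkene geometry and 1,2-addition of the alkenyllithium to formaldehyde gives the Z,Z-allylic alcohol.

Step 5
Reactants: 12 (2Z,6Z)-9-(1,3-dioxolan-2-yl)-3,7-dimethylnona-2,6-dien-1-ol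
Product: 13 2-[(3Z,7Z)-9-bromo-3,7-dimethylnona-3,7-dien-1-yl]-1,3-dioxolane
Conditions: CBr4, PPh3, CH2Cl2, −20 °C
Reagents that add atoms: carbon tetrabromide (BrC(Br)(Br)Br)
Why: Appel bromination of the primary allylic alcohol at low temperature is an SN2 displacement and should keep the position and Z geometry of the allylic alkene.

Step 6
Reactants: 14 5-bromobenzene-1,3-diol
Product: 15 1-bromo-3,5-bis(tert-butyldimethylsilyloxy)benzene
Conditions: TBSCl, imidazole, DMF, 20 °C
Reagents that add atoms: tert-butyldimethylsilyl chloride (CC(C)(C)[Si](C)(C)Cl)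
Why: Standard silylation masks both phenols as ethers that tolerate Grignard formation, iodination and the later aryl Grignard step and are removed by fluoride.

Step 7
Reactants: 15 1-bromo-3,5-bis(tert-butyldimethylsilyloxy)benzene; 16 (R)-2-methyloxirane
Product: 18 (R)-1-[3,5-bis(tert-butyldimethylsilyloxy)phenyl]propan-2-ol, via aryl Grignard reagent 17 (not isolated)
Conditions: Mg, THF, 40 °C; CuI (10 mol %), 16, −30 → 0 °C; aq. NH4Cl
Reagents that add atoms: none
Why: Copper-catalysed epoxide opening by the aryl Grignard reagent occurs at the unsubstituted carbon, so the stereocentre of (R)-propylene oxide is carried unchanged into the future C3 (R).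

Step 8
Reactants: 18 (R)-1-[3,5-bis(tert-butyldimethylsilyloxy)phenyl]propan-2-ol
Product: 19 (R)-1-[3,5-bis(tert-butyldimethylsilyloxy)-2,6-diiodophenyl]propan-2-ol
Conditions: NIS (2.2 equiv), TFA (10 mol %), MeCN, 0 → 20 °C
Reagents that add atoms: N-iodosuccinimide (O=C1CCC(=O)N1I)
Why: Electrophilic aromatic iodination should go to the two equivalent positions ortho to the side chain and para to a silyloxy group, the position between the two silyloxy groups being the most hindered, so the symmetric diiodide defines the substitution pattern without a regiochemical choice.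

Step 9
Reactants: 19 (R)-1-[3,5-bis(tert-butyldimethylsilyloxy)-2,6-diiodophenyl]propan-2-ol
Product: 20 (R)-6,8-bis(tert-butyldimethylsilyloxy)-5-iodo-3-methylisochroman-1-one
Conditions: PdCl2(PPh3)2 (5 mol %), CO (1 atm), Et3N, DMF, 70 °C
Reagents that add atoms: carbon monoxide ([C-]#[O+])
Why: Palladium-catalysed carbonylative lactonisation (oxidative addition to zerovalent palladium, CO insertion, capture of the acylpalladium by the secondary alcohol) closes the six-membered lactone; either iodide gives the same product and the remaining iodide marks C5.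

Step 10
Reactants: 20 (R)-6,8-bis(tert-butyldimethylsilyloxy)-5-iodo-3-methylisochroman-1-one; 13 2-[(3Z,7Z)-9-bromo-3,7-dimethylnona-3,7-dien-1-yl]-1,3-dioxolane
Product: 22 (R)-6,8-bis(tert-butyldimethylsilyloxy)-5-[(2Z,6Z)-9-(1,3-dioxolan-2-yl)-3,7-dimethylnona-2,6-dien-1-yl]-3-methylisochroman-1-one, via arylmagnesium chloride 21 (not isolated)
Conditions: i-PrMgCl·LiCl (1.1 equiv), THF, −40 °C; Li2CuCl4 (5 mol %), 13, −40 → 0 °C
Reagents that add atoms: none
Why: Iodine–magnesium exchange at −40 °C tolerates the hindered lactone, and copper-catalysed SN2 allylation of the aryl Grignard reagent with the primary allylic bromide (γ carbon fully substituted) should form the aryl–C1′ bond with retention of the Z geometry.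

Step 11
Reactants: 22 (R)-6,8-bis(tert-butyldimethylsilyloxy)-5-[(2Z,6Z)-9-(1,3-dioxolan-2-yl)-3,7-dimethylnona-2,6-dien-1-yl]-3-methylisochroman-1-one
Product: 23 (R)-5-[(2Z,6Z)-9-(1,3-dioxolan-2-yl)-3,7-dimethylnona-2,6-dien-1-yl]-6,8-dihydroxy-3-methylisochroman-1-one
Conditions: TBAF, AcOH, THF, 0 °C
Reagents that add atoms: none
Why: Fluoride-mediated desilylation, buffered with acetic acid to spare the lactone, frees both phenols while the acetal and alkenes are inert.

Step 12
Reactants: 23 (R)-5-[(2Z,6Z)-9-(1,3-dioxolan-2-yl)-3,7-dimethylnona-2,6-dien-1-yl]-6,8-dihydroxy-3-methylisochroman-1-one; 24 allyl 2-bromo-2-methylpropanoate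
Product: 25 allyl 2-{[(R)-5-[(2Z,6Z)-9-(1,3-dioxolan-2-yl)-3,7-dimethylnona-2,6-dien-1-yl]-8-hydroxy-3-methyl-1-oxoisochroman-6-yl]oxy}-2-methylpropanoate
Conditions: Cs2CO3, DMF, 60 °C
Reagents that add atoms: none
Why: Williamson-type etherification with a tertiary α-bromo ester (the usual entry to α-aryloxyisobutyrates) should occur at the more acidic C6 phenol para to the lactone carbonyl, the C8 phenol being held in its hydrogen bond.

Step 13
Reactants: 25 allyl 2-{[(R)-5-[(2Z,6Z)-9-(1,3-dioxolan-2-yl)-3,7-dimethylnona-2,6-dien-1-yl]-8-hydroxy-3-methyl-1-oxoisochroman-6-yl]oxy}-2-methylpropanoate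
Product: 27 2-{[(R)-5-[(2Z,6Z)-3,7-dimethyl-10-oxodeca-2,6-dien-1-yl]-8-hydroxy-3-methyl-1-oxoisochroman-6-yl]oxy}-2-methylpropanoic acid, via acetal acid 26 (not isolated)
Conditions: Pd(PPh3)4 (5 mol %), morpholine, THF, 20 °C; then 2 M HCl, THF/H2O, 20 °C
Reagents that add atoms: water (O)
Why: Tsuji–Trost deallylation (zerovalent palladium, morpholine as allyl acceptor) frees the acid under neutral conditions and dilute aqueous acid then hydrolyses the dioxolane to the aldehyde without affecting the lactone, the aryl ether or the Z alkenes.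

Step 14
Reactants: 27 2-{[(R)-5-[(2Z,6Z)-3,7-dimethyl-10-oxodeca-2,6-dien-1-yl]-8-hydroxy-3-methyl-1-oxoisochroman-6-yl]oxy}-2-methylpropanoic acid
Product: 28 4,5,6,7-tetrachloro-1,3-dioxoisoindolin-2-yl 2-{[(R)-5-[(2Z,6Z)-3,7-dimethyl-10-oxodeca-2,6-dien-1-yl]-8-hydroxy-3-methyl-1-oxoisochroman-6-yl]oxy}-2-methylpropanoate
Conditions: N-hydroxytetrachlorophthalimide, DIC, DMAP (10 mol %), CH2Cl2, 20 °C
Reagents that add atoms: N-hydroxytetrachlorophthalimide (O=C1N(O)C(=O)c2c(Cl)c(Cl)c(Cl)c(Cl)c12)
Why: Carbodiimide (Steglich-type) esterification converts the hindered acid into its redox-active N-acyloxyphthalimide ester, with the aldehyde and the hydrogen-bonded phenol as spectators.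

Step 15
Reactants: 28 4,5,6,7-tetrachloro-1,3-dioxoisoindolin-2-yl 2-{[(R)-5-[(2Z,6Z)-3,7-dimethyl-10-oxodeca-2,6-dien-1-yl]-8-hydroxy-3-methyl-1-oxoisochroman-6-yl]oxy}-2-methylpropanoate
Product: 31 C10′-epimeric mixture of chrysomutanin (14-membered macrocyclic alcohol; both configurations at the carbinol carbon), via tertiary radical 29 (not isolated), via alkylchromium 30 (not isolated)
Conditions: CrCl2 (8 equiv), THF/DMF 3:1, 25 °C, 28 added by syringe pump over 12 h (final 0.002 M); aq. potassium sodium tartrate work-up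
Reagents that add atoms: none
Why: Proposed new method: divalent chromium transfers one electron to the tetrachlorophthalimide ester of 28, which fragments with loss of CO2 to the tertiary α-aryloxyalkyl radical 29; a second divalent chromium captures 29 as the tertiary alkylchromium 30 (trivalent chromium), a carbon nucleophile that adds to the tethered C10′ aldehyde, following the closest known reaction types, the intermolecular CrCl2-mediated decarboxylative addition of redox-active esters to aldehydes and Nozaki–Hiyama–Kishi macrocyclisations. The 14-membered ring is closed in the 14-exo-trig mode by this carbonyl addition, which at the same time builds the fully substituted aryl ether carbon next to the carbinol, a union of two carbons that are both natively electrophilic. The new carbinol stereocentre has no controlling element, because the C3 stereocentre of the lactone is remote, so 31 is expected as a mixture of both epimers, which steps 16 and 17 converge. The step needs capture of 29 by chromium to outrun its 6-exo addition to the C2′=C3′ alkene and needs 30 to choose the aldehyde over the lactone: the first should be secured by a standing excess of CrCl2 against slowly added 28 (the competing cyclisation is polarity-mismatched and would join the radical carbon to a carbon next to a fully substituted centre), the second by the known aldehyde selectivity of organochromium reagents. Syringe-pump addition to high dilution should suppress intermolecular addition.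

Step 16
Reactants: 31 C10′-epimeric mixture of chrysomutanin
Product: 32 10′-oxochrysomutanin (macrocyclic ketone; carbinol of the target oxidised to C=O)
Conditions: Dess–Martin periodinane, NaHCO3, CH2Cl2, 0 → 20 °C
Reagents that add atoms: none
Why: Dess–Martin oxidation converts both carbinol epimers into one ketone, erasing the uncontrolled centre, while the hydrogen-bonded phenol and the alkenes should be inert under buffered conditions.

Step 17
Reactants: 32 10′-oxochrysomutanin
Product: 33 chrysomutanin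
Conditions: (R)-2-methyl-CBS-oxazaborolidine (0.5 equiv), catecholborane (2 equiv), toluene, −78 → −40 °C; MeOH, then aq. NaHCO3
Reagents that add atoms: none
Why: CBS reduction with the (R)-oxazaborolidine should deliver hydride to the ketone face that keeps the large C(CH3)2OAr group away from the catalyst, which by the usual model gives the (S)-carbinol, and catecholborane at low temperature leaves the lactone and the alkenes untouched.

**Compound list**

1 | 2-(2-bromoethyl)-1,3-dioxolane | BrCCC1OCCO1 | starting material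
2 | [2-(1,3-dioxolan-2-yl)ethyl]magnesium bromide | Br[Mg]CCC1OCCO1 | intermediate
3 | [2-(1,3-dioxolan-2-yl)ethyl]copper | [Cu]CCC1OCCO1 | intermediate
4 | [(Z)-4-(1,3-dioxolan-2-yl)-2-methylbut-1-en-1-yl]copper | [Cu]/C=C(/C)CCC1OCCO1 | intermediate
5 | (Z)-6-(1,3-dioxolan-2-yl)-4-methylhex-3-en-1-ol | OCC/C=C(/C)CCC1OCCO1 | intermediate
6 | 2-[(Z)-6-iodo-3-methylhex-3-en-1-yl]-1,3-dioxolane | ICC/C=C(/C)CCC1OCCO1 | intermediate
7 | [(Z)-6-(1,3-dioxolan-2-yl)-4-methylhex-3-en-1-yl]magnesium iodide | I[Mg]CC/C=C(/C)CCC1OCCO1 | intermediate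
8 | [(Z)-6-(1,3-dioxolan-2-yl)-4-methylhex-3-en-1-yl]copper | [Cu]CC/C=C(/C)CCC1OCCO1 | intermediate
9 | [(1Z,5Z)-8-(1,3-dioxolan-2-yl)-2,6-dimethylocta-1,5-dien-1-yl]copper | [Cu]/C=C(/C)CC/C=C(/C)CCC1OCCO1 | intermediate
10 | 2-[(3Z,7Z)-8-iodo-3,7-dimethylocta-3,7-dien-1-yl]-1,3-dioxolane | I/C=C(/C)CC/C=C(/C)CCC1OCCO1 | intermediate
11 | [(1Z,5Z)-8-(1,3-dioxolan-2-yl)-2,6-dimethylocta-1,5-dien-1-yl]lithium | [Li]/C=C(/C)CC/C=C(/C)CCC1OCCO1 | intermediate
12 | (2Z,6Z)-9-(1,3-dioxolan-2-yl)-3,7-dimethylnona-2,6-dien-1-ol | OC/C=C(/C)CC/C=C(/C)CCC1OCCO1 | intermediate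
13 | 2-[(3Z,7Z)-9-bromo-3,7-dimethylnona-3,7-dien-1-yl]-1,3-dioxolane | BrC/C=C(/C)CC/C=C(/C)CCC1OCCO1 | intermediate
14 | 5-bromobenzene-1,3-diol | Oc1cc(O)cc(Br)c1 | starting material
15 | 1-bromo-3,5-bis(tert-butyldimethylsilyloxy)benzene | Brc1cc(O[Si](C)(C)C(C)(C)C)cc(O[Si](C)(C)C(C)(C)C)c1 | intermediate
16 | (R)-2-methyloxirane | C[C@@H]1CO1 | starting material
17 | [3,5-bis(tert-butyldimethylsilyloxy)phenyl]magnesium bromide | Br[Mg]c1cc(O[Si](C)(C)C(C)(C)C)cc(O[Si](C)(C)C(C)(C)C)c1 | intermediate
18 | (R)-1-[3,5-bis(tert-butyldimethylsilyloxy)phenyl]propan-2-ol | C[C@@H](O)Cc1cc(O[Si](C)(C)C(C)(C)C)cc(O[Si](C)(C)C(C)(C)C)c1 | intermediate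
19 | (R)-1-[3,5-bis(tert-butyldimethylsilyloxy)-2,6-diiodophenyl]propan-2-ol | C[C@@H](O)Cc1c(I)c(O[Si](C)(C)C(C)(C)C)cc(O[Si](C)(C)C(C)(C)C)c1I | intermediate
20 | (R)-6,8-bis(tert-butyldimethylsilyloxy)-5-iodo-3-methylisochroman-1-one | C[C@@H]1Cc2c(I)c(O[Si](C)(C)C(C)(C)C)cc(O[Si](C)(C)C(C)(C)C)c2C(=O)O1 | intermediate
21 | [(R)-6,8-bis(tert-butyldimethylsilyloxy)-3-methyl-1-oxoisochroman-5-yl]magnesium chloride | C[C@@H]1Cc2c([Mg]Cl)c(O[Si](C)(C)C(C)(C)C)cc(O[Si](C)(C)C(C)(C)C)c2C(=O)O1 | intermediate
22 | (R)-6,8-bis(tert-butyldimethylsilyloxy)-5-[(2Z,6Z)-9-(1,3-dioxolan-2-yl)-3,7-dimethylnona-2,6-dien-1-yl]-3-methylisochroman-1-one | C[C@@H]1Cc2c(C/C=C(/C)CC/C=C(/C)CCC3OCCO3)c(O[Si](C)(C)C(C)(C)C)cc(O[Si](C)(C)C(C)(C)C)c2C(=O)O1 | intermediate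
23 | (R)-5-[(2Z,6Z)-9-(1,3-dioxolan-2-yl)-3,7-dimethylnona-2,6-dien-1-yl]-6,8-dihydroxy-3-methylisochroman-1-one | C[C@@H]1Cc2c(C/C=C(/C)CC/C=C(/C)CCC3OCCO3)c(O)cc(O)c2C(=O)O1 | intermediate
24 | allyl 2-bromo-2-methylpropanoate | C=CCOC(=O)C(C)(C)Br | starting material
25 | allyl 2-{[(R)-5-[(2Z,6Z)-9-(1,3-dioxolan-2-yl)-3,7-dimethylnona-2,6-dien-1-yl]-8-hydroxy-3-methyl-1-oxoisochroman-6-yl]oxy}-2-methylpropanoate | C[C@@H]1Cc2c(C/C=C(/C)CC/C=C(/C)CCC3OCCO3)c(OC(C)(C)C(=O)OCC=C)cc(O)c2C(=O)O1 | intermediate
26 | 2-{[(R)-5-[(2Z,6Z)-9-(1,3-dioxolan-2-yl)-3,7-dimethylnona-2,6-dien-1-yl]-8-hydroxy-3-methyl-1-oxoisochroman-6-yl]oxy}-2-methylpropanoic acid | C[C@@H]1Cc2c(C/C=C(/C)CC/C=C(/C)CCC3OCCO3)c(OC(C)(C)C(=O)O)cc(O)c2C(=O)O1 | intermediate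
27 | 2-{[(R)-5-[(2Z,6Z)-3,7-dimethyl-10-oxodeca-2,6-dien-1-yl]-8-hydroxy-3-methyl-1-oxoisochroman-6-yl]oxy}-2-methylpropanoic acid | C[C@@H]1Cc2c(C/C=C(/C)CC/C=C(/C)CCC=O)c(OC(C)(C)C(=O)O)cc(O)c2C(=O)O1 | intermediate
28 | 4,5,6,7-tetrachloro-1,3-dioxoisoindolin-2-yl ester of acid 27 | C[C@@H]1Cc2c(C/C=C(/C)CC/C=C(/C)CCC=O)c(OC(C)(C)C(=O)ON3C(=O)c4c(Cl)c(Cl)c(Cl)c(Cl)c4C3=O)cc(O)c2C(=O)O1 | intermediate
29 | tertiary α-aryloxyalkyl radical (2-aryloxyprop-2-yl radical on O6 of the aldehyde-bearing isochromanone) | C[C@@H]1Cc2c(C/C=C(/C)CC/C=C(/C)CCC=O)c(O[C](C)C)cc(O)c2C(=O)O1 | intermediate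
30 | dichloro(2-aryloxyprop-2-yl)chromium derived from radical 29 | C[C@@H]1Cc2c(C/C=C(/C)CC/C=C(/C)CCC=O)c(OC(C)(C)[Cr](Cl)Cl)cc(O)c2C(=O)O1 | intermediate
31 | C10′-epimeric mixture of chrysomutanin (macrocyclic alcohol, carbinol carbon unassigned, C3 R, both ring alkenes as in the target) | C/C1=C/Cc2c(cc(O)c3c2C[C@@H](C)OC3=O)OC(C)(C)C(O)CC/C(C)=C\CC1 | intermediate
32 | 10′-oxochrysomutanin (macrocyclic α-aryloxy ketone) | C/C1=C/Cc2c(cc(O)c3c2C[C@@H](C)OC3=O)OC(C)(C)C(=O)CC/C(C)=C\CC1 | intermediate
33 | chrysomutanin | C/C1=C/Cc2c(cc(O)c3c2C[C@@H](C)OC3=O)OC(C)(C)[C@@H](O)CC/C(C)=C\CC1 | target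

**Step count and risks**

Total steps: 17. Longest linear sequence: 13 steps (steps 1–5, then 10–17).

Steps most likely to fail:

1. Step 15 (proposed new method). Radical 29 may add 6-exo to the C2′=C3′ alkene or be reduced and protonated before the slow 14-membered closure, and the congested alkylchromium 30 may add so slowly that oligomers form. The fallback uses known reactions and closes the ring one bond further along (C9′–C10′): the carboxyl carbon of the aryloxyisobutyrate is kept as the ketone carbon and the former aldehyde carbon is expelled. It sets out from 27. Pinnick oxidation (NaClO2, NaH2PO4, 2-methyl-2-butene, t-BuOH/H2O) should give the diacid F1, and TMSCHN2 in toluene/MeOH the dimethyl ester F2. A Dieckmann-type macrocyclic Claisen condensation (LiN(SiMe3)2, 3.3 equiv, THF, high dilution, −78 → 0 °C), in which the only enolisable ester (the chain ester) is acylated by the non-enolisable aryloxyisobutyrate ester, should give the macrocyclic β-keto ester F3. Krapcho demethoxycarbonylation (LiCl, wet DMSO, 130 °C) then leads to ketone 32, where the route is rejoined before step 17.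

2. Step 10. Attack at the γ carbon (SN2′), erosion of the Z geometry through allyl-metal intermediates, or slow exchange that lets the Grignard reagents attack the lactone may spoil the coupling. The fallback moves the bond formed to C1′–C2′, an sp3–sp2 coupling without allyl-metal species; it sets out from 20. Stille coupling with (tributylstannyl)methanol (Pd(PPh3)4, dioxane, 90 °C) should give the benzylic alcohol F4, CBr4/PPh3 the benzylic bromide F5, and zinc insertion (Zn dust, LiCl, THF) the benzylzinc bromide F6. Negishi coupling of F6 with alkenyl iodide 10 (Pd(OAc)2, SPhos, THF, 25 °C), which proceeds with retention at the alkenyl carbon, leads to 22, where the route is rejoined; the chain then needs only steps 1–3.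

3. Step 12. Substitution at the tertiary bromide next to the C5 side chain may be slow, so that elimination of 24 (with conjugate addition of the phenoxide to the resulting methacrylate) or alkylation at O8 competes. The fallback is a Bargellini-type etherification that avoids the tertiary halide; it sets out from 23. 1,1,1-Trichloro-2-methylpropan-2-ol with powdered NaOH in acetone (0 → 20 °C) generates a gem-dichloroepoxide that the C6 phenoxide opens at the tertiary carbon, and mild acidification should give the acetal acid 26 directly, where the route is rejoined at the acid-hydrolysis stage of step 13; no compound outside the list is made (F0).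

Further compounds
F1 | step 15 | 2-{[(R)-5-[(2Z,6Z)-9-carboxy-3,7-dimethylnona-2,6-dien-1-yl]-8-hydroxy-3-methyl-1-oxoisochroman-6-yl]oxy}-2-methylpropanoic acid (diacid) | C[C@@H]1Cc2c(C/C=C(/C)CC/C=C(/C)CCC(=O)O)c(OC(C)(C)C(=O)O)cc(O)c2C(=O)O1
F2 | step 15 | dimethyl ester of diacid F1 | C[C@@H]1Cc2c(C/C=C(/C)CC/C=C(/C)CCC(=O)OC)c(OC(C)(C)C(=O)OC)cc(O)c2C(=O)O1
F3 | step 15 | macrocyclic β-keto ester (ketone 32 carrying a methoxycarbonyl group on C9′) | C/C1=C/Cc2c(cc(O)c3c2C[C@@H](C)OC3=O)OC(C)(C)C(=O)C(C(=O)OC)C/C(C)=C\CC1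
F4 | step 10 | (R)-6,8-bis(tert-butyldimethylsilyloxy)-5-(hydroxymethyl)-3-methylisochroman-1-one | C[C@@H]1Cc2c(CO)c(O[Si](C)(C)C(C)(C)C)cc(O[Si](C)(C)C(C)(C)C)c2C(=O)O1
F5 | step 10 | (R)-5-(bromomethyl)-6,8-bis(tert-butyldimethylsilyloxy)-3-methylisochroman-1-one | C[C@@H]1Cc2c(CBr)c(O[Si](C)(C)C(C)(C)C)cc(O[Si](C)(C)C(C)(C)C)c2C(=O)O1
F6 | step 10 | {[(R)-6,8-bis(tert-butyldimethylsilyloxy)-3-methyl-1-oxoisochroman-5-yl]methyl}zinc bromide | C[C@@H]1Cc2c(C[Zn]Br)c(O[Si](C)(C)C(C)(C)C)cc(O[Si](C)(C)C(C)(C)C)c2C(=O)O1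
F0 | step 12 | none | none
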